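## Numbering of the compounds

TBS = tert-butyldimethylsilyl. The ring B building blocks 4–9 carry chromene numbering: C6 (formyl or propenal) becomes C1' of the flavan, C7 = C2', C8 = C3', C8a = C4', C4a = C5'. "Ar" in 12–15 is 8-(TBS-oxy)-2,2-dimethyl-7-(3-methylbut-2-en-1-yl)-2H-chromen-6-yl.

1 3,4-dihydroxybenzaldehyde; 2 3-chloro-3-methylbut-1-yne; 3 the 4-O-(1,1-dimethylpropargyl) ether of 1; 4 8-hydroxy-2,2-dimethyl-2H-chromene-6-carbaldehyde; 5 its 8-O-(1,1-dimethylpropargyl) ether; 6 the 8-O-(1,1-dimethylallyl) ether; 7 the 7-prenyl-8-hydroxy aldehyde; 8 its TBS ether; 9 the derived (E)-cinnamaldehyde; 10 2,4-dihydroxybenzaldehyde; 11 its 4-O-TBS ether; 12 the 2-aryl-2H-chromene-3-carbaldehyde; 13 the trimethylsilyl enol ether of 14 (made in the flask); 14 the chromane-3-carbaldehyde; 15 the bis-TBS flavan; 16 Kazinol B.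

## Analysis of the target

Kazinol B is a (2S)-flavan. Ring C (O1, C2, C3, C4) is fused to ring A (C4a–C8a, OH on C7) and carries ring B on C2. Ring B is substituted on five positions: prenyl on C2', OH on C3', and a 2,2-dimethyl-2H-pyran (ring D) fused through oxygen on C4' and carbon on C5'. C2 is the only stereocenter, so there is nothing to relay from; its absolute configuration must come from a reagent or catalyst, and it sits next to the crowded C1'–C2' flank. The sensitive groups are the trisubstituted prenyl alkene, the cis-styrenyl alkene of ring D, two phenols, and the C2–O1 benzylic ether, which lies para to O4' and ionises under acid. The 3'-OH/2'-prenyl pair also cyclises to a dimethylchroman under acid. Acidic deprotection and unselective hydrogenation are therefore excluded. A plain C3=C4 alkene in ring C would be almost identical in reactivity to the ring D alkene, so it could not be reduced selectively. The strategy rests on one feature of ring C: O1 and C4 are bonded to neighbouring carbons of ring A (C8a and C4a), so ring A with O1 and C4 is a salicylaldehyde, and C2–C3 with the aryl group on C2 is the β,α pair of a cinnamaldehyde. C3 is unsubstituted in the target, so the enal carbon that drives the annulation must later leave as CO. While it is present it marks C3=C4 as the only electron-poor alkene.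

## Retrosynthetic reasoning

16 to 15 (O–Si bonds). Both phenols are carried as silyl ethers and freed last. Fluoride is the one deprotection that leaves the acid-labile C2–O1 ether, the prenyl phenol and both alkenes untouched.

15 to 14 (C3–CHO bond). A formyl group is added to C3 in the retrosynthetic sense. It is what allows ring C to be built and selectively saturated, and it can be removed by a neutral rhodium-mediated decarbonylation that does not touch C2.

14 to 12 through 13 (C3–C4 saturation). In 12 the formyl group polarises C3=C4, so a nucleophilic hydride attacks C4 and ignores the prenyl and ring D alkenes. The forward step must intercept the C3 enolate as silyl enol ether 13, because that enolate has the ring A aryloxide on C2 as a β leaving group.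

12 to 9 and 11 (O1–C2 and C3–C4 bonds). These two bonds join ring A to the C2–C3 unit, and cutting both gives two aldehydes of similar size. Forming O1–C2 by conjugate addition creates the stereocenter under catalyst control. The forward reaction has to deliver the phenol of 11 to one face of the β carbon of 9, close ring C by aldol reaction, and dehydrate.

11 to 10 (O–Si bond). Only the 4-OH of 10 is silylated; the 2-OH, hydrogen-bonded to the formyl group, stays free for the annulation.

9 to 8 (Cα=Cβ bond). A two-carbon Wittig homologation turns the aryl aldehyde into the (E)-enal.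

8 to 7 to 6 (O–Si bond, then the C7–CH2 bond of the prenyl group). The prenyl group is traced back to a tertiary allyl ether on O8. A [3,3] shift can only deliver it to C7, the one free ortho position, so the regiochemistry of the crowded ring is enforced.

6 to 5 to 4 and 2 (alkene from alkyne, then the O8–C bond). The tertiary allyl ether comes from the propargyl ether by semi-hydrogenation, and that ether from phenol 4 and the tertiary propargylic chloride 2.

4 to 3 to 1 and 2 (ring D: C4a–C4 bond, then the O–C bond). Ring D is unravelled to an aryl propargyl ether on the more acidic 4-OH of 1. Its thermal rearrangement can only reach the single free ortho carbon. The same chloride 2 serves both etherifications, so ring D and the prenyl group come from one five-carbon reagent.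

## Alternatives that were turned down

Alternative 1: Ring A is built instead of bought. The disconnection cuts C4a–C5 and C8–C8a. C5–C8 come from 3-(trimethylsilyl)but-3-en-2-one A3, and the rest from the (6S)-6-aryl δ-lactone A2, whose stereocenter would come from an asymmetric ketone reduction.
- Forward key step: the lithium enolate of A2 adds to A3 (Michael addition). An alkoxide base then lets the methyl ketone enolate acylate on the lactone carbonyl, which closes a cyclohexane-1,3-dione and frees the C2 alkoxide, giving hydroxy dione A1.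
- For it: C2 is set early by robust chemistry, away from any crowded catalytic step, and is never next to an enolisable carbon. On this point it is stronger than the chosen route.
- Against it: A1 is still far from a flavan. The benzylic alcohol must be cyclised onto the dione under acid, at a carbinol that ionises easily because O4' is para. The cyclohexenone must then be dehydrogenated to a phenol, and the usual oxidants also attack the prenyl group, the ring D alkene and the benzylic positions. The MOM ether on O3' needs acid for removal.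
- Comparison: it is a long linear route that makes ring A atom by atom. The chosen route takes ring A ready-made at the right oxidation level and needs no oxidation once the alkenes are present.

Alternative 2: The disconnection is the aryl–oxygen bond O1–C8a.
- Forward key step: lithium 2,2,6,6-tetramethylpiperidide A6 converts bromo alcohol A5 into its alkoxide and, by removing H8 between bromine and the MOM ether, into the C8–C8a aryne. The tethered alkoxide adds to C8a and gives the bis-MOM ether A4.
- For it: C2 comes from an open-chain asymmetric ketone reduction, which is more predictable than a catalytic addition beside a prenyl group. The ring closure gives the flavan directly, with nothing to remove from C3 and no reduction of ring C. On both points it is stronger.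
- Against it: the amide base meets the doubly activated benzylic/allylic CH2 of the prenyl group and the C4 benzylic hydrogens. The aryne meets two electron-rich alkenes (ene reaction, [2+2] addition). A5 needs its own linear assembly with a bromide that must survive. The two MOM groups come off only with acid, which the C2 ether and the prenyl phenol do not tolerate.
- Comparison: the length is similar. The chosen route offers weakly acidic or neutral conditions throughout and a fluoride-only deprotection.

Alternative 3: Ring D is made last; the disconnection is C5'–C4'' and O–C2'' of ring D.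
- Forward key step: catechol flavan A8 and Ti(OEt)4 A10 give a titanium aryloxide, which condenses at C5' with 3-methylbut-2-enal A9. Loss of water gives an ortho-quinone methide, and oxa-6π closure gives A7.
- For it: one step, and the regiochemistry is enforced because C5' is the only free position ortho to a phenol. In regiocontrol it equals the chosen ring D construction, and it is one step shorter for that ring.
- Against it: it does not address ring C or C2. A8 must still be made as a single enantiomer, now with an oxidation-prone free catechol and an ortho-prenyl phenol. The hot, Lewis acidic condensation is applied to the acid-sensitive C2–O1 ether on the most valuable intermediate.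
- Comparison: the chosen route builds ring D first, on the cheapest intermediate, by a purely thermal rearrangement, and concentrates the risk in one catalytic step that forms ring C and C2 together.

Key step: step 9

Remark on the chemistry (assumption): the sense of induction of the (S)-configured catalyst in step 9 is derived from the usual shielding model of its E,s-trans iminium ions. It should be confirmed on 12 or on 16; should it prove opposite, the (R)-configured catalyst is used in the same way.

## Route

Step 1
Reactants: 1 3,4-dihydroxybenzaldehyde; 2 3-chloro-3-methylbut-1-yne (1.05 equiv)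
Product: 3 3-hydroxy-4-(2-methylbut-3-yn-2-yloxy)benzaldehyde
Conditions: DBU (1.1 equiv), CuCl2·2H2O (0.1 mol%), MeCN, −5 to 0 °C
Reagents that add atoms: none
Why: Copper-catalysed propargylic etherification of a phenoxide with the tertiary propargylic chloride 2, a stable commercial liquid that needs no activation in the flask. With about one equivalent of base only the 4-OH, para to the formyl group and much the more acidic phenol, is ionised, so the ether forms on O4.

Step 2
Reactants: 3 3-hydroxy-4-(2-methylbut-3-yn-2-yloxy)benzaldehyde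
Product: 4 8-hydroxy-2,2-dimethyl-2H-chromene-6-carbaldehyde
Conditions: o-xylene, 140 °C, Ar
Reagents that add atoms: none
Why: Aryl propargyl ether Claisen rearrangement, then 1,5-hydrogen shift and oxa-6π electrocyclisation, gives the 2,2-dimethyl-2H-chromene. The ether oxygen has a single free ortho carbon, so ring D can form in one way only.

Step 3
Reactants: 4 8-hydroxy-2,2-dimethyl-2H-chromene-6-carbaldehyde; 2 3-chloro-3-methylbut-1-yne (1.2 equiv)
Product: 5 2,2-dimethyl-8-(2-methylbut-3-yn-2-yloxy)-2H-chromene-6-carbaldehyde
Conditions: DBU (1.3 equiv), CuCl2·2H2O (0.1 mol%), MeCN, 0 °C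
Reagents that add atoms: none
Why: The same copper-catalysed propargylic etherification on the only phenol left. It runs at 0 °C, far below the temperature at which the new ether would rearrange.

Step 4
Reactants: 5 2,2-dimethyl-8-(2-methylbut-3-yn-2-yloxy)-2H-chromene-6-carbaldehyde
Product: 6 2,2-dimethyl-8-(2-methylbut-3-en-2-yloxy)-2H-chromene-6-carbaldehyde
Conditions: H2 (1 atm), Pd/CaCO3 poisoned with Pb(OAc)2 (Lindlar catalyst), quinoline, EtOAc, rt, stopped after 1 equiv H2
Reagents that add atoms: none
Why: Lindlar semi-hydrogenation of a terminal alkyne to a vinyl group. The poisoned catalyst turns over the alkyne much faster than the ring D alkene, which is cis-disubstituted and flanked by a quaternary carbon, or the aldehyde.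

Step 5
Reactants: 6 2,2-dimethyl-8-(2-methylbut-3-en-2-yloxy)-2H-chromene-6-carbaldehyde
Product: 7 8-hydroxy-2,2-dimethyl-7-(3-methylbut-2-en-1-yl)-2H-chromene-6-carbaldehyde
Conditions: o-xylene, 130 °C, Ar
Reagents that add atoms: none
Why: Aromatic Claisen rearrangement of a 1,1-dimethylallyl aryl ether. The [3,3] shift bonds the terminal CH2 to C7, the only free position ortho to O8, and rearomatisation gives the phenol with a normal prenyl group.

Step 6
Reactants: 7 8-hydroxy-2,2-dimethyl-7-(3-methylbut-2-en-1-yl)-2H-chromene-6-carbaldehyde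
Product: 8 8-(tert-butyldimethylsilyloxy)-2,2-dimethyl-7-(3-methylbut-2-en-1-yl)-2H-chromene-6-carbaldehyde
Conditions: TBSCl, imidazole, DMF, rt
Reagents that add atoms: tert-butyldimethylsilyl chloride, CC(C)(C)[Si](C)(C)Cl
Why: Standard silylation of a phenol. The silyl ether keeps the phenol away from the copper hydride and the chlorosilane of step 10 and is removable by fluoride alone.

Step 7
Reactants: 8 8-(tert-butyldimethylsilyloxy)-2,2-dimethyl-7-(3-methylbut-2-en-1-yl)-2H-chromene-6-carbaldehyde
Product: 9 (E)-3-[8-(tert-butyldimethylsilyloxy)-2,2-dimethyl-7-(3-methylbut-2-en-1-yl)-2H-chromen-6-yl]prop-2-enal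
Conditions: Ph3P=CHCHO (1.5 equiv), PhMe, 90 °C
Reagents that add atoms: (triphenylphosphoranylidene)acetaldehyde, O=CC=P(c1ccccc1)(c1ccccc1)c1ccccc1
Why: Wittig reaction with a formyl-stabilised ylide gives the (E)-enal in one step. A limited excess of ylide keeps a second homologation of the product low.

Step 8
Reactants: 10 2,4-dihydroxybenzaldehyde
Product: 11 4-(tert-butyldimethylsilyloxy)-2-hydroxybenzaldehyde
Conditions: TBSCl (1.05 equiv), imidazole, CH2Cl2, 0 °C
Reagents that add atoms: tert-butyldimethylsilyl chloride, CC(C)(C)[Si](C)(C)Cl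
Why: Selective monosilylation. The 2-OH is hydrogen-bonded to the formyl oxygen and hindered, while the 4-OH is free and more acidic, so the phenol needed for ring C stays unprotected.

Step 9
Reactants: 9 (E)-3-[8-(tert-butyldimethylsilyloxy)-2,2-dimethyl-7-(3-methylbut-2-en-1-yl)-2H-chromen-6-yl]prop-2-enal; 11 4-(tert-butyldimethylsilyloxy)-2-hydroxybenzaldehyde (1.2 equiv)
Product: 12 (2R)-7-(tert-butyldimethylsilyloxy)-2-Ar-2H-chromene-3-carbaldehyde
Conditions: (S)-2-[diphenyl(trimethylsilyloxy)methyl]pyrrolidine (20 mol%), 2-nitrobenzoic acid (20 mol%), 4 Å MS, PhMe, 0 °C to rt, dark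
Reagents that add atoms: none
Why: The amine condenses with enal 9 to an E-configured, s-trans iminium ion, one face of which is covered by the diphenyl(silyloxy)methyl group, so the phenol of 11 adds to the β carbon from the open face (oxa-Michael, O1–C2) and sets C2; with the (S)-catalyst this face gives descriptor R in 12, which is the spatial arrangement of (2S)-16. The enamine so formed attacks the neighbouring aryl aldehyde (C3–C4) in a 6-(enolexo)-exo-trig aldol closure of ring C, and loss of water gives the conjugated iminium ion, which hydrolyses and returns the catalyst. The closest known reaction type is the diarylprolinol silyl ether catalysed oxa-Michael–aldol condensation of salicylaldehydes with cinnamaldehydes to 2-aryl-2H-chromene-3-carbaldehydes. The oxa-Michael step is reversible and the dehydration makes the sequence irreversible; afterwards C3 bears no hydrogen, so C2 can no longer be lost by retro-addition. The step needs enantiofacial selectivity at C2 and chemoselectivity between the two aldehydes: only 9 can form a conjugated iminium ion, only 11 has a phenol ortho to a formyl group, and the other phenols of rings A and B are silylated. 2-Nitrobenzoic acid speeds iminium formation and dehydration, and the sieves take up the water. Light is excluded because 2H-chromenes can open reversibly to ortho-quinone methides, which would erode C2.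

Step 10
Reactants: 12 (2R)-7-(tert-butyldimethylsilyloxy)-2-Ar-2H-chromene-3-carbaldehyde
Product: 14 (2S,3RS)-7-(tert-butyldimethylsilyloxy)-2-Ar-3,4-dihydro-2H-chromene-3-carbaldehyde (both C3 epimers), via trimethylsilyl enol ether 13 (not isolated)
Conditions: [(Ph3P)CuH]6 (0.25 equiv), Me3SiCl (3 equiv), PhH–THF, rt; then aq. citrate buffer (pH 4), THF, 0 °C; crude 14 used at once without chromatography
Reagents that add atoms: none
Why: Conjugate reduction of an enal by [(Ph3P)CuH]6 with a chlorosilane present (reductive silylation): hydride goes to C4, the only alkene carbon made electrophilic by the formyl group, and the unpolarised prenyl and ring D alkenes do not react. The copper enolate at C3 is silylated on oxygen as it forms, before it can expel the ring A aryloxide from C2 (E1cB), and mild acid then protonates C3 of 13 to give 14. C3 forms as a mixture, which does not matter because it becomes CH2; C2 keeps its arrangement and is now named S because the aryl group outranks the saturated C3.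

Step 11
Reactants: 14 (2S,3RS)-7-(tert-butyldimethylsilyloxy)-2-Ar-3,4-dihydro-2H-chromene-3-carbaldehyde
Product: 15 (2S)-7-(tert-butyldimethylsilyloxy)-2-Ar-3,4-dihydro-2H-chromene
Conditions: RhCl(PPh3)3 (1.1 equiv), PhMe, 90 °C, Ar
Reagents that add atoms: none
Why: Tsuji–Wilkinson decarbonylation: oxidative addition of the formyl C–H bond to monovalent rhodium, extrusion of CO and C–H reductive elimination replace CHO by H under neutral, base-free conditions. C2 is not involved, and the alkenes are inert to the complex in the absence of hydrogen.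

Step 12
Reactants: 15 (2S)-7-(tert-butyldimethylsilyloxy)-2-Ar-3,4-dihydro-2H-chromene
Product: 16 Kazinol B, (2S)-2-[8-hydroxy-2,2-dimethyl-7-(3-methylbut-2-en-1-yl)-2H-chromen-6-yl]-3,4-dihydro-2H-chromen-7-ol
Conditions: Bu4NF (2.5 equiv), AcOH (2.5 equiv), THF, 0 °C
Reagents that add atoms: none
Why: Fluoride cleaves both aryl silyl ethers. Acetic acid buffers the phenoxides, so the electron-rich phenols are not oxidised and the C2 benzylic ether sees neither strong acid nor strong base.

## Compound list

1 | 3,4-dihydroxybenzaldehyde | O=Cc1ccc(O)c(O)c1 | starting material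
2 | 3-chloro-3-methylbut-1-yne | CC(C)(Cl)C#C | starting material
3 | 3-hydroxy-4-(2-methylbut-3-yn-2-yloxy)benzaldehyde | O=Cc1ccc(OC(C)(C)C#C)c(O)c1 | intermediate
4 | 8-hydroxy-2,2-dimethyl-2H-chromene-6-carbaldehyde | O=Cc1cc(O)c2OC(C)(C)C=Cc2c1 | intermediate
5 | 2,2-dimethyl-8-(2-methylbut-3-yn-2-yloxy)-2H-chromene-6-carbaldehyde | O=Cc1cc(OC(C)(C)C#C)c2OC(C)(C)C=Cc2c1 | intermediate
6 | 2,2-dimethyl-8-(2-methylbut-3-en-2-yloxy)-2H-chromene-6-carbaldehyde | O=Cc1cc(OC(C)(C)C=C)c2OC(C)(C)C=Cc2c1 | intermediate
7 | 8-hydroxy-2,2-dimethyl-7-(3-methylbut-2-en-1-yl)-2H-chromene-6-carbaldehyde | O=Cc1cc2C=CC(C)(C)Oc2c(O)c1CC=C(C)C | intermediate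
8 | 8-(tert-butyldimethylsilyloxy)-2,2-dimethyl-7-(3-methylbut-2-en-1-yl)-2H-chromene-6-carbaldehyde | O=Cc1cc2C=CC(C)(C)Oc2c(O[Si](C)(C)C(C)(C)C)c1CC=C(C)C | intermediate
9 | (E)-3-[8-(tert-butyldimethylsilyloxy)-2,2-dimethyl-7-(3-methylbut-2-en-1-yl)-2H-chromen-6-yl]prop-2-enal | O=C/C=C/c1cc2C=CC(C)(C)Oc2c(O[Si](C)(C)C(C)(C)C)c1CC=C(C)C | intermediate
10 | 2,4-dihydroxybenzaldehyde | O=Cc1ccc(O)cc1O | starting material
11 | 4-(tert-butyldimethylsilyloxy)-2-hydroxybenzaldehyde | O=Cc1ccc(O[Si](C)(C)C(C)(C)C)cc1O | intermediate
12 | (2R)-7-(tert-butyldimethylsilyloxy)-2-[8-(tert-butyldimethylsilyloxy)-2,2-dimethyl-7-(3-methylbut-2-en-1-yl)-2H-chromen-6-yl]-2H-chromene-3-carbaldehyde | CC(C)=CCc1c([C@@H]2C(C=O)=Cc3ccc(O[Si](C)(C)C(C)(C)C)cc3O2)cc2c(c1O[Si](C)(C)C(C)(C)C)OC(C)(C)C=C2 | intermediate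
13 | (2R)-7-(tert-butyldimethylsilyloxy)-2-[8-(tert-butyldimethylsilyloxy)-2,2-dimethyl-7-(3-methylbut-2-en-1-yl)-2H-chromen-6-yl]-3-[(trimethylsilyloxy)methylidene]-3,4-dihydro-2H-chromene (E/Z mixture) | CC(C)=CCc1c([C@@H]2C(=CO[Si](C)(C)C)Cc3ccc(O[Si](C)(C)C(C)(C)C)cc3O2)cc2c(c1O[Si](C)(C)C(C)(C)C)OC(C)(C)C=C2 | intermediate
14 | (2S,3RS)-7-(tert-butyldimethylsilyloxy)-2-[8-(tert-butyldimethylsilyloxy)-2,2-dimethyl-7-(3-methylbut-2-en-1-yl)-2H-chromen-6-yl]-3,4-dihydro-2H-chromene-3-carbaldehyde | CC(C)=CCc1c([C@@H]2C(C=O)Cc3ccc(O[Si](C)(C)C(C)(C)C)cc3O2)cc2c(c1O[Si](C)(C)C(C)(C)C)OC(C)(C)C=C2 | intermediate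
15 | (2S)-7-(tert-butyldimethylsilyloxy)-2-[8-(tert-butyldimethylsilyloxy)-2,2-dimethyl-7-(3-methylbut-2-en-1-yl)-2H-chromen-6-yl]-3,4-dihydro-2H-chromene | CC(C)=CCc1c([C@@H]2CCc3ccc(O[Si](C)(C)C(C)(C)C)cc3O2)cc2c(c1O[Si](C)(C)C(C)(C)C)OC(C)(C)C=C2 | intermediate
16 | Kazinol B, (2S)-2-[8-hydroxy-2,2-dimethyl-7-(3-methylbut-2-en-1-yl)-2H-chromen-6-yl]-3,4-dihydro-2H-chromen-7-ol | CC(C)=CCc1c([C@@H]2CCc3ccc(O)cc3O2)cc2c(c1O)OC(C)(C)C=C2 | target

## Step count and least certain steps

Total: 12 steps. Longest linear sequence: 11 steps (steps 1–7 and 9–12, from 1); step 8 is a one-step branch.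

Step 9 (key step). The ortho prenyl group twists ring B out of the plane of the iminium ion and sits close to the shielding group, which may erode facial selectivity. The electron-rich, hindered iminium ion may also add the phenol slowly, so that the reversible addition stalls before the aldol closure.
Fallback, from 6, returning at 16: Wittig reaction of 6 with Ph3P=CHCHO in THF at 60 °C, below the temperature of the Claisen shift, gives (E)-3-[2,2-dimethyl-8-(2-methylbut-3-en-2-yloxy)-2H-chromen-6-yl]prop-2-enal F1, an enal without an ortho substituent. Under the conditions of step 9, F1 and 11 give (2R)-7-(tert-butyldimethylsilyloxy)-2-[2,2-dimethyl-8-(2-methylbut-3-en-2-yloxy)-2H-chromen-6-yl]-2H-chromene-3-carbaldehyde F2. Reductive silylation as in step 10 gives its trimethylsilyl enol ether F3 and, after buffered hydrolysis, (2S,3RS)-7-(tert-butyldimethylsilyloxy)-2-[2,2-dimethyl-8-(2-methylbut-3-en-2-yloxy)-2H-chromen-6-yl]-3,4-dihydro-2H-chromene-3-carbaldehyde F4. RhCl(PPh3)3 in PhMe at 90 °C gives (2S)-7-(tert-butyldimethylsilyloxy)-2-[2,2-dimethyl-8-(2-methylbut-3-en-2-yloxy)-2H-chromen-6-yl]-3,4-dihydro-2H-chromene F5. Heating in o-xylene at 130 °C moves the prenyl group to C2', the only free ortho position, and gives kazinol B 7-O-tert-butyldimethylsilyl ether F6 (the same compound as A7). Bu4NF/AcOH in THF gives 16. The Claisen shift is placed after saturation of ring C because a 2H-chromene might not hold C2 at 130 °C.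

Step 10. The copper enolate may expel the ring A aryloxide before it is silylated, which opens ring C; re-closure would not be selective. Competing 1,2-reduction of the formyl group is also possible.
Fallback, from 12, returning at 14: i-Bu2AlH in CH2Cl2 at −78 °C reduces only the formyl group, without any enolate, to [(2R)-7-(tert-butyldimethylsilyloxy)-2-Ar-2H-chromen-3-yl]methanol F7. The iridium hydride made from [Ir(cod)(PCy3)(py)]PF6 and H2 (THF, rt, H2 then purged) isomerises this primary allylic alcohol to the enol, which tautomerises to 14 under neutral conditions. The hydroxyl group binds the metal, so the other alkenes are not engaged.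

Step 11. CO extrusion from a secondary acyl rhodium species may be slow. At the temperature then required, β-hydride loss from the alkyl rhodium hydride (dehydrogenation of ring C) or thermal loss of the aryloxide from 14 may compete.
Fallback, from 14, returning at 15: Pinnick oxidation (NaClO2, NaH2PO4, 2-methylbut-2-ene, t-BuOH/H2O) gives (2S,3RS)-7-(tert-butyldimethylsilyloxy)-2-Ar-3,4-dihydro-2H-chromene-3-carboxylic acid F8. DCC and 1-hydroxypyridine-2(1H)-thione (CH2Cl2, 0 °C, dark, no amine base) give its 2-thioxopyridin-1(2H)-yl ester F9. Barton decarboxylation (visible light, t-BuSH, PhMe, rt) gives 15; the thiol should trap the C3 radical before it can fragment.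

Step 7. Olefination of a hindered, electron-rich aldehyde may be incomplete, and the product may be homologated a second time to the dienal.
Fallback, from 8, returning at 9: Horner–Wadsworth–Emmons reaction ((EtO)2P(O)CH2CO2Et, NaH, THF, 0 °C to rt) gives ethyl (E)-3-[8-(tert-butyldimethylsilyloxy)-2,2-dimethyl-7-(3-methylbut-2-en-1-yl)-2H-chromen-6-yl]prop-2-enoate F10. i-Bu2AlH (CH2Cl2, −78 °C) gives (E)-3-[8-(tert-butyldimethylsilyloxy)-2,2-dimethyl-7-(3-methylbut-2-en-1-yl)-2H-chromen-6-yl]prop-2-en-1-ol F11, and MnO2 (CH2Cl2, rt) gives 9.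

Step 4. The vinyl group may be over-hydrogenated to an ethyl group, giving an ether that cannot rearrange, and the ring D alkene may take up hydrogen slowly.
Fallback, from 4, returning at 6 (replaces steps 3 and 4): tert-butyl 2-methylbut-3-en-2-yl carbonate F12, made from 2-methylbut-3-en-2-ol and Boc2O with catalytic DMAP, reacts with 4 and Pd(PPh3)4 (2 mol%) in THF at 0 °C. This decarboxylative Tsuji–Trost etherification through a zerovalent-palladium-derived dimethylallyl complex places the phenoxide on the tertiary terminus and gives 6.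

## Further compounds

F1 | step 9 | (E)-3-[2,2-dimethyl-8-(2-methylbut-3-en-2-yloxy)-2H-chromen-6-yl]prop-2-enal | O=C/C=C/c1cc(OC(C)(C)C=C)c2OC(C)(C)C=Cc2c1
F2 | step 9 | (2R)-7-(tert-butyldimethylsilyloxy)-2-[2,2-dimethyl-8-(2-methylbut-3-en-2-yloxy)-2H-chromen-6-yl]-2H-chromene-3-carbaldehyde | C=CC(C)(C)Oc1cc([C@@H]2C(C=O)=Cc3ccc(O[Si](C)(C)C(C)(C)C)cc3O2)cc2C=CC(C)(C)Oc12
F3 | step 9 | (2R)-7-(tert-butyldimethylsilyloxy)-2-[2,2-dimethyl-8-(2-methylbut-3-en-2-yloxy)-2H-chromen-6-yl]-3-[(trimethylsilyloxy)methylidene]-3,4-dihydro-2H-chromene | C=CC(C)(C)Oc1cc([C@@H]2C(=CO[Si](C)(C)C)Cc3ccc(O[Si](C)(C)C(C)(C)C)cc3O2)cc2C=CC(C)(C)Oc12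
F4 | step 9 | (2S,3RS)-7-(tert-butyldimethylsilyloxy)-2-[2,2-dimethyl-8-(2-methylbut-3-en-2-yloxy)-2H-chromen-6-yl]-3,4-dihydro-2H-chromene-3-carbaldehyde | C=CC(C)(C)Oc1cc([C@@H]2C(C=O)Cc3ccc(O[Si](C)(C)C(C)(C)C)cc3O2)cc2C=CC(C)(C)Oc12
F5 | step 9 | (2S)-7-(tert-butyldimethylsilyloxy)-2-[2,2-dimethyl-8-(2-methylbut-3-en-2-yloxy)-2H-chromen-6-yl]-3,4-dihydro-2H-chromene | C=CC(C)(C)Oc1cc([C@@H]2CCc3ccc(O[Si](C)(C)C(C)(C)C)cc3O2)cc2C=CC(C)(C)Oc12
F6 | step 9 | kazinol B 7-O-tert-butyldimethylsilyl ether | CC(C)=CCc1c([C@@H]2CCc3ccc(O[Si](C)(C)C(C)(C)C)cc3O2)cc2c(c1O)OC(C)(C)C=C2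
F7 | step 10 | [(2R)-7-(tert-butyldimethylsilyloxy)-2-[8-(tert-butyldimethylsilyloxy)-2,2-dimethyl-7-(3-methylbut-2-en-1-yl)-2H-chromen-6-yl]-2H-chromen-3-yl]methanol | CC(C)=CCc1c([C@@H]2C(CO)=Cc3ccc(O[Si](C)(C)C(C)(C)C)cc3O2)cc2c(c1O[Si](C)(C)C(C)(C)C)OC(C)(C)C=C2
F8 | step 11 | (2S,3RS)-7-(tert-butyldimethylsilyloxy)-2-[8-(tert-butyldimethylsilyloxy)-2,2-dimethyl-7-(3-methylbut-2-en-1-yl)-2H-chromen-6-yl]-3,4-dihydro-2H-chromene-3-carboxylic acid | CC(C)=CCc1c([C@@H]2C(C(=O)O)Cc3ccc(O[Si](C)(C)C(C)(C)C)cc3O2)cc2c(c1O[Si](C)(C)C(C)(C)C)OC(C)(C)C=C2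
F9 | step 11 | 2-thioxopyridin-1(2H)-yl ester of F8 | CC(C)=CCc1c([C@@H]2C(C(=O)On4ccccc4=S)Cc3ccc(O[Si](C)(C)C(C)(C)C)cc3O2)cc2c(c1O[Si](C)(C)C(C)(C)C)OC(C)(C)C=C2
F10 | step 7 | ethyl (E)-3-[8-(tert-butyldimethylsilyloxy)-2,2-dimethyl-7-(3-methylbut-2-en-1-yl)-2H-chromen-6-yl]prop-2-enoate | CCOC(=O)/C=C/c1cc2C=CC(C)(C)Oc2c(O[Si](C)(C)C(C)(C)C)c1CC=C(C)C
F11 | step 7 | (E)-3-[8-(tert-butyldimethylsilyloxy)-2,2-dimethyl-7-(3-methylbut-2-en-1-yl)-2H-chromen-6-yl]prop-2-en-1-ol | OC/C=C/c1cc2C=CC(C)(C)Oc2c(O[Si](C)(C)C(C)(C)C)c1CC=C(C)C
F12 | step 4 | tert-butyl 2-methylbut-3-en-2-yl carbonate | C=CC(C)(C)OC(=O)OC(C)(C)C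
A1 | alternative 1 | 4-[(3S)-3-aryl-3-hydroxypropyl]cyclohexane-1,3-dione (aryl = 8-(methoxymethoxy)-2,2-dimethyl-7-prenyl-2H-chromen-6-yl) | CC(C)=CCc1c([C@@H](O)CCC3CCC(=O)CC3=O)cc2c(c1OCOC)OC(C)(C)C=C2
A2 | alternative 1 | (6S)-6-[8-(methoxymethoxy)-2,2-dimethyl-7-(3-methylbut-2-en-1-yl)-2H-chromen-6-yl]oxan-2-one | CC(C)=CCc1c([C@@H]3CCCC(=O)O3)cc2c(c1OCOC)OC(C)(C)C=C2
A3 | alternative 1 | 3-(trimethylsilyl)but-3-en-2-one | CC(=O)C(=C)[Si](C)(C)C
A4 | alternative 2 | kazinol B bis(methoxymethyl) ether | CC(C)=CCc1c([C@@H]2CCc3ccc(OCOC)cc3O2)cc2c(c1OCOC)OC(C)(C)C=C2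
A5 | alternative 2 | (1S)-3-[2-bromo-4-(methoxymethoxy)phenyl]-1-[8-(methoxymethoxy)-2,2-dimethyl-7-(3-methylbut-2-en-1-yl)-2H-chromen-6-yl]propan-1-ol | CC(C)=CCc1c([C@@H](O)CCc3ccc(OCOC)cc3Br)cc2c(c1OCOC)OC(C)(C)C=C2
A6 | alternative 2 | lithium 2,2,6,6-tetramethylpiperidide | [Li]N1C(C)(C)CCCC1(C)C
A7 | alternative 3 | kazinol B 7-O-tert-butyldimethylsilyl ether | CC(C)=CCc1c([C@@H]2CCc3ccc(O[Si](C)(C)C(C)(C)C)cc3O2)cc2c(c1O)OC(C)(C)C=C2
A8 | alternative 3 | 4-[(2S)-7-(tert-butyldimethylsilyloxy)-3,4-dihydro-2H-chromen-2-yl]-3-(3-methylbut-2-en-1-yl)benzene-1,2-diol | CC(C)=CCc1c([C@@H]2CCc3ccc(O[Si](C)(C)C(C)(C)C)cc3O2)ccc(O)c1O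
A9 | alternative 3 | 3-methylbut-2-enal | CC(C)=CC=O
A10 | alternative 3 | titanium tetraethoxide, Ti(OEt)4 | CCO[Ti](OCC)(OCC)OCC
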